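The earlier runs and the new flask were generated by integration for substances that don't exist, and the scatter is random.

Count every amount in percent of the substrate charged.

- dawn: substrate 40 mM; gas phase 2.2 mM (held); run made earlier
- flask: substrate 20 mM; gas phase 2.2 mM (held); time 1.0 h

dawn run (percent of the substrate charged)

| time / min | target / % | substrate / % |
|---|---|---|
| 0.500 | 1.5 | 91.5 |
| 1.00 | 2.2 | 83.1 |
| 2.50 | 6.8 | 61.2 |
| 6.00 | 14.1 | 27.7 |

(standard deviation of a reading: 0.5 percentage points)

- the earlier runs were read with a standard deviation of 0.5 percentage points
- at the start none of the gas phase is in solution

* amount of target at 1.0 h, in percent of the substrate charged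
* concentration of dissolved gas in solution at 1.0 h, in percent of saturation

Hold the flask against the dawn run: the same gas, half the substrate. Treat the dawn substrate as first order. Its half-life reads 3.24 min, far shorter than the flask's 1.0 h. So expect the flask's yield to equal the share of lost substrate that stands as target.

Now write the gas balance. A saturated solution holds gas for 5.50% of the dawn charge, yet dawn target reaches 14.1%. If target takes up gas, the gas must keep crossing from the gas phase during the run. The flask's saturated solution holds twice that gas per charge, so expect a better share than early in the dawn run.

Read the shares. The early dawn share is 17.5%. The late share is 21.8%: target gained per substrate lost between the last two dawn readings, a stretch selectivity. It is higher, though a scatter of 0.5 percentage points makes both rough. Over that stretch dawn substrate falls from 122% to 55.4% of the flask's charge, so my reckoning for the flask is the late share.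

The forecast says 25% target and 97% of saturation, higher on yield than mine, arguing that “selectivity runs from about 0.21 at 20 mM to about 0.3 near zero”.

The flask gives 20.8% target and 100% of saturation.

    target ⇌ isomer of the product (K = 0.750, k = 0.00160 s⁻¹)
    gas phase ⇌ dissolved gas, rate k2*(csat - [dissolved gas]) (kL = 0.0170 s⁻¹)
    substrate + dissolved gas → target (k = 1.40 L mol⁻¹ s⁻¹)
    substrate → side product A (k = 0.00240 s⁻¹)
    substrate + target → side product B (k = 0.0380 L mol⁻¹ s⁻¹)

With 0% substrate left, the flask's target standing per substrate lost is its yield, 1 point under the late share. At 0.0443 h, flask substrate passes into side product A 1.6 times as fast as into target. The flask ends with 59.3% side product A and 15.6% isomer of the product beside 20.8% target. The neighbour flask, charged with 5.0 mM substrate, keeps 0% substrate and ends at 26.1% target, 4.3 points over the late share.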